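## Retrosynthetic overview

1. Ring D (the oxocene) is closed last by ring-closing metathesis at C17=C18, between an allyl ether on O13 and a 3-methylbut-3-enyl chain on C14; the chain is grown from a C15 ester on C14.
2. Rings B and C are formed together from a monocyclic ring A precursor by an intramolecular Diels–Alder reaction that makes C8–C9 and C13–C14. The diene is the (1E,3Z)-dienol silyl ether C9=C11–C12=C13(OSiEt3)Me on C10; the dienophile is the (E)-enoate C8(Me)=C14–C15O2Me, held on C5 through C6–C7.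
3. Enabling feature: ring C (C8, C9, C11, C12, C13, C14) is a cyclohexane in which a four-carbon unit C9–C11–C12–C13 is joined to a two-carbon unit C8–C14. C13 carries O and Me (the terminus of a methyl ketone dienol ether), C14 carries C15 (room for an activating ester), C8 carries Me in (E)-isoprenoid geometry, and C8–C9 is also the B/C fusion, so ring B (C10, C5, C6, C7) is the tether.
4. The ring A precursor comes from 2,4,4-trimethylcyclohex-2-enone: copper-catalysed conjugate addition with enolate acylation sets C5 and C10 (trans), and a vinylogous Mukaiyama aldol sets C6 and brings C7, C8, C14 and C15.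
5. Order of ring formation: A (bought) → B + C (key step, which also sets C8, C9, C13, C14) → D.

Key step: step 10

Remark on numbering: atoms carry the cheilanthane-type numbering of the target. Ring A = C1–C5, C10; ring B = C5–C10; ring C = C8, C9, C11–C14; ring D = C13, O, C19, C18, C17, C16, C15, C14. Methyl groups sit on C4 (two), C8, C10, C13 and C17. α means below and β above the plane of the usual terpenoid drawing.

Assumption: in the two catalyst-controlled steps (1 and 7) the antipode of the chiral ligand or catalyst that gives the drawn configuration is used; both antipodes are available.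

## Route

Step 1
Reactants: 1 2,4,4-trimethylcyclohex-2-en-1-one; 2 (chloromethyl)dimethyl(propan-2-yloxy)silane; 3 pent-4-enoyl chloride
Product: 6 (2S,3S)-3-{[dimethyl(propan-2-yloxy)silyl]methyl}-2,4,4-trimethyl-2-(pent-4-enoyl)cyclohexan-1-one, via silylmethyl Grignard reagent 4 (not isolated), via magnesium enolate 5 (not isolated)
Conditions: 2, Mg, Et2O; Cu(OTf)2 (5 mol%), chiral imidazolinium salt (N-heterocyclic carbene precursor, 6 mol%), Et2O, −30 °C, then 1; then 3, −78 → 0 °C
Reagents that add atoms: none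
Why: Copper-catalysed asymmetric conjugate addition of the silylmethyl Grignard reagent (a masked hydroxymethyl group) to the α-methyl enone should set C5 under ligand control and give the regiodefined tetrasubstituted magnesium enolate, whose C-acylation occurs anti to the new C5 substituent, so that the acyl carbon C9 and the C6 carbon end up trans across C10–C5 (tandem conjugate addition and enolate trapping).

Step 2
Reactants: 6 (2S,3S)-diketone
Product: 7 (1Z)-1-[(1S,6S)-6-{[dimethyl(propan-2-yloxy)silyl]methyl}-1,5,5-trimethyl-2-(trifluoromethanesulfonyloxy)cyclohex-2-en-1-yl]penta-1,4-dien-1-yl trifluoromethanesulfonate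
Conditions: KN(SiMe3)2 (2.3 equiv), THF, −78 °C; PhNTf2 (2.3 equiv), −78 → 0 °C
Reagents that add atoms: N-phenylbis(trifluoromethanesulfonimide), O=S(=O)(N(c1ccccc1)S(=O)(=O)C(F)(F)F)C(F)(F)F
Why: Each ketone has a single enolisable α-position (C2 and C11), so double deprotonation and O-sulfonylation are regiospecific, and the bulky quaternary C10 should force the (Z)-enolate of the acyclic ketone (enol triflate formation).

Step 3
Reactants: 7 bis(enol triflate)
Product: 8 dimethyl(propan-2-yloxy){[(1S,2S)-2,6,6-trimethyl-2-[(1E)-penta-1,4-dien-1-yl]cyclohex-3-en-1-yl]methyl}silane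
Conditions: Pd(OAc)2 (5 mol%), PPh3 (10 mol%), HCO2H, Bu3N, DMF, 50 °C
Reagents that add atoms: none
Why: Zerovalent palladium inserts into both vinyl C–O bonds and formate delivers hydride with retention of alkene geometry, which removes the C1 oxygen as a ring alkene and turns the acyl group into the (E)-C9=C11 alkene (palladium-catalysed formate reduction of enol triflates).

Step 4
Reactants: 8 alkoxysilane
Product: 9 [(1S,2S)-2,6,6-trimethyl-2-[(1E)-penta-1,4-dien-1-yl]cyclohex-3-en-1-yl]methanol
Conditions: H2O2 (30% aq.), KF, KHCO3, THF/MeOH, rt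
Reagents that add atoms: hydrogen peroxide, OO
Why: Tamao–Fleming oxidation converts the C–Si bond of the alkoxysilane into C–OH and leaves the three alkenes untouched, which unmasks the C6 hydroxymethyl group.

Step 5
Reactants: 9 primary alcohol
Product: 10 (1S,2S)-2,6,6-trimethyl-2-[(1E)-penta-1,4-dien-1-yl]cyclohex-3-ene-1-carbaldehyde
Conditions: Dess–Martin periodinane, pyridine, CH2Cl2, 0 °C → rt
Reagents that add atoms: none
Why: Dess–Martin oxidation under buffered conditions should give the hindered aldehyde without epimerising the α-centre C5 or touching the skipped diene.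

Step 6
Reactants: 11 methyl 3-methylbut-2-enoate
Product: 12 [(1-methoxy-3-methylbuta-1,3-dien-1-yl)oxy]trimethylsilane
Conditions: LiN(iPr)2, THF, −78 °C; Me3SiCl, −78 °C → rt; distillation
Reagents that add atoms: chlorotrimethylsilane, C[Si](C)(C)Cl
Why: Kinetic γ-deprotonation of the β-methyl enoate and O-silylation give the vinylogous silyl ketene acetal (silyl dienolate formation); its ketene acetal geometry is of no consequence.

Step 7
Reactants: 10 aldehyde; 12 silyl dienolate
Product: 13 methyl (2E,5S)-5-hydroxy-3-methyl-5-[(1S,2S)-2,6,6-trimethyl-2-[(1E)-penta-1,4-dien-1-yl]cyclohex-3-en-1-yl]pent-2-enoate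
Conditions: N-tosyltryptophan-derived B-phenyl-1,3,2-oxazaborolidin-5-one (30 mol%), iPrOH (1 equiv), EtCN, −78 °C
Reagents that add atoms: none
Why: Vinylogous Mukaiyama aldol addition through the γ-carbon of the dienolate should form C6–C7 together with the (E)-trisubstituted enoate, and the chiral boron Lewis acid is meant to set the C6 carbinol by reagent control over the hindered α-branched aldehyde.

Step 8
Reactants: 13 δ-hydroxy enoate
Product: 14 methyl (2E,5S)-5-[(tert-butyldimethylsilyl)oxy]-3-methyl-5-[(1S,2S)-2,6,6-trimethyl-2-[(1E)-penta-1,4-dien-1-yl]cyclohex-3-en-1-yl]pent-2-enoate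
Conditions: tBuMe2SiOTf, 2,6-lutidine, CH2Cl2, −78 → 0 °C
Reagents that add atoms: tert-butyldimethylsilyl trifluoromethanesulfonate, CC(C)(C)[Si](C)(C)OS(=O)(=O)C(F)(F)F
Why: Silylation with the silyl triflate protects the hindered secondary C6 alcohol as a robust ether that will sit equatorial (6α) in the cycloaddition (silyl ether formation).

Step 9
Reactants: 14 silyl ether
Product: 15 methyl (2E,5S)-5-[(tert-butyldimethylsilyl)oxy]-3-methyl-5-[(1S,2R)-2,6,6-trimethyl-2-[(1E)-4-oxopent-1-en-1-yl]cyclohex-3-en-1-yl]pent-2-enoate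
Conditions: PdCl2 (10 mol%), CuCl (co-catalyst), O2 (1 atm), DMF/H2O, rt
Reagents that add atoms: water, O
Why: Wacker oxidation with divalent palladium is selective for the only monosubstituted alkene and gives the methyl ketone at C13 (Markovnikov), which leaves the (E)-C9=C11 alkene β,γ to the new carbonyl.

Step 10
Reactants: 15 β,γ-unsaturated methyl ketone
Product: 17 tricyclic ring A/B/C ester (14β-CO2Me; 13α-OSiEt3; 13β-Me; 6α-OSiMe2tBu; 1-ene; 11-ene), via triethylsilyl dienol ether 16 (not isolated)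
Conditions: Et3SiOTf (1.3 equiv), Et3N (2 equiv), CH2Cl2, −78 → 0 °C; solvent exchange to toluene, 2,6-di-tert-butyl-4-methylphenol (trace), sealed tube, 130 °C
Reagents that add atoms: triethylsilyl trifluoromethanesulfonate, CC[Si](CC)(CC)OS(=O)(=O)C(F)(F)F
Why: Soft enolisation removes the doubly activated C12–H and should give the conjugated (1E,3Z)-1-silyloxydiene 16 (O on C13 cis to C11, favoured by allylic 1,3-strain), which on heating undergoes a concerted, asynchronous, normal-electron-demand intramolecular Diels–Alder reaction with the (E)-β,β-disubstituted enoate to form C8–C9 and C13–C14. The closest known reaction type is the thermal type 1 intramolecular Diels–Alder reaction of 1,7,9-decatrienoates that carry a 1-silyloxydiene, which gives trans-fused octalins. Ring B is closed in the fused mode through the four-atom tether C10–C5–C6–C7 in a chair-like arrangement, and ring C is the cyclohexene made by the [4+2] bond pair itself. C9 is controlled by the existing C5 and C10 centres, because the trans-diequatorial tether on ring A and the equatorial C6 silyloxy group allow only the chair that puts H9 anti to the C10 methyl; C8 and C14 follow from the (E)-dienophile in the ester-endo transition state (8β-Me, 14β-CO2Me, trans B/C fusion), and C13 follows from the diene geometry (inside O becomes 13α, outside methyl 13β). The step needs endo over exo selectivity and the (3Z)-enol ether: the exo mode would put C14 with its ester, instead of the small C8 methyl, syn-axial to the C10 methyl, and the (3E)-isomer with an inside methyl reaches the s-cis conformation only with difficulty and should stay behind. Regiochemistry is fixed by the tether and is electronically matched, since the oxygen-bearing C13 bonds to the α-carbon C14 and the nucleophilic C9 to the β-carbon C8.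

Step 11
Reactants: 17 tricyclic diene ester
Product: 18 saturated tricyclic ester (14β-CO2Me, 13α-OSiEt3, 13β-Me, 6α-OSiMe2tBu)
Conditions: H2 (1 atm), PtO2, EtOAc, rt
Reagents that add atoms: none
Why: Catalytic hydrogenation saturates the two cis-disubstituted ring alkenes (C1=C2 and C11=C12) without creating a stereocentre, while the ester and both silyl ethers are inert.

Step 12
Reactants: 18 saturated ester
Product: 19 primary alcohol (14β-CH2OH, 13α-OSiEt3, 6α-OSiMe2tBu)
Conditions: LiAlH4, THF, 0 °C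
Reagents that add atoms: none
Why: Hydride reduction of the ester gives the C15 alcohol, and keeping O13 silylated excludes retro-aldol opening of ring C (LiAlH4 reduction).

Step 13
Reactants: 19 primary alcohol
Product: 20 primary iodide (14β-CH2I, 13α-OSiEt3, 6α-OSiMe2tBu)
Conditions: I2, PPh3, imidazole, toluene/MeCN, rt
Reagents that add atoms: iodine, II
Why: Appel-type iodination converts the primary alcohol into the iodide under near-neutral conditions that spare both silyl ethers.

Step 14
Reactants: 20 primary iodide; 21 tributyl(2-methylprop-2-en-1-yl)stannane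
Product: 22 14β-(3-methylbut-3-en-1-yl) tricycle (13α-OSiEt3, 6α-OSiMe2tBu)
Conditions: 21 (2 equiv), 2,2'-azobis(2-methylpropionitrile) (cat.), benzene, 80 °C
Reagents that add atoms: none
Why: Keck radical allylation generates the primary C15 radical from the iodide, which adds to the stannane and expels the tributyltin radical, so the C15–C16 bond forms at a position too hindered for a reliable SN2 coupling and no stereocentre is touched.

Step 15
Reactants: 22 bis(silyl ether)
Product: 23 tertiary alcohol (13α-OH, 13β-Me, 6α-OSiMe2tBu, 14β-(3-methylbut-3-en-1-yl))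
Conditions: HF·pyridine, pyridine, THF, 0 °C
Reagents that add atoms: none
Why: Buffered hydrogen fluoride cleaves the triethylsilyl ether much faster than the hindered tert-butyldimethylsilyl ether and so frees only the tertiary C13 alcohol (selective desilylation).

Step 16
Reactants: 23 tertiary alcohol; 24 3-bromoprop-1-ene
Product: 25 allyl ether (13α-O-allyl, 6α-OSiMe2tBu, 14β-(3-methylbut-3-en-1-yl))
Conditions: KH, THF, 0 °C; 24, Bu4NI (cat.), 0 °C → rt
Reagents that add atoms: none
Why: Williamson etherification of the potassium tertiary alkoxide with the allylic bromide puts C19 and C18 on O13, while O6 stays protected.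

Step 17
Reactants: 25 allyl ether
Product: 26 6-O-tert-butyldimethylsilyl ether of the target (tetracyclic, ring D closed, 17Z)
Conditions: second-generation Grubbs catalyst (H2IMes)(PCy3)Cl2Ru=CHPh (10 mol%), toluene (high dilution), 80 °C
Reagents that add atoms: none
Why: Ring-closing metathesis between the allyl ether and the 1,1-disubstituted alkene closes the eight-membered ring D, helped by the gauche trans-diequatorial C13–O and C14–C15 bonds, and the ring size enforces the (Z)-trisubstituted C17=C18 alkene.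

Step 18
Reactants: 26 silyl ether
Product: 27 target CNP0179324.1, (5S,6S,8R,9R,10R,13S,14S,17Z)-configured 6α-hydroxy tetracyclic oxocene ether
Conditions: Bu4NF, THF, 60 °C
Reagents that add atoms: none
Why: Fluoride cleaves the last silyl ether and reveals the equatorial 6α-hydroxyl without touching the allylic ether of ring D (desilylation).

## Compound list

1 | 2,4,4-trimethylcyclohex-2-en-1-one | CC1=CC(C)(C)CCC1=O | starting material
2 | (chloromethyl)dimethyl(propan-2-yloxy)silane | CC(C)O[Si](C)(C)CCl | starting material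
3 | pent-4-enoyl chloride | C=CCCC(=O)Cl | starting material
4 | {[dimethyl(propan-2-yloxy)silyl]methyl}magnesium chloride | CC(C)O[Si](C)(C)C[Mg]Cl | intermediate (not isolated)
5 | chloromagnesium (3S)-3-{[dimethyl(propan-2-yloxy)silyl]methyl}-2,4,4-trimethylcyclohex-1-en-1-olate | CC1=C(O[Mg]Cl)CCC(C)(C)[C@@H]1C[Si](C)(C)OC(C)C | intermediate (not isolated)
6 | (2S,3S)-3-{[dimethyl(propan-2-yloxy)silyl]methyl}-2,4,4-trimethyl-2-(pent-4-enoyl)cyclohexan-1-one (acyl and silylmethyl groups trans) | C=CCCC(=O)[C@@]1(C)C(=O)CCC(C)(C)[C@@H]1C[Si](C)(C)OC(C)C | intermediate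
7 | (1Z)-1-[(1S,6S)-6-{[dimethyl(propan-2-yloxy)silyl]methyl}-1,5,5-trimethyl-2-(trifluoromethanesulfonyloxy)cyclohex-2-en-1-yl]penta-1,4-dien-1-yl trifluoromethanesulfonate | C=CC/C=C(\OS(=O)(=O)C(F)(F)F)[C@@]1(C)C(OS(=O)(=O)C(F)(F)F)=CCC(C)(C)[C@@H]1C[Si](C)(C)OC(C)C | intermediate
8 | dimethyl(propan-2-yloxy){[(1S,2S)-2,6,6-trimethyl-2-[(1E)-penta-1,4-dien-1-yl]cyclohex-3-en-1-yl]methyl}silane | C=CC/C=C/[C@@]1(C)C=CCC(C)(C)[C@@H]1C[Si](C)(C)OC(C)C | intermediate
9 | [(1S,2S)-2,6,6-trimethyl-2-[(1E)-penta-1,4-dien-1-yl]cyclohex-3-en-1-yl]methanol | C=CC/C=C/[C@@]1(C)C=CCC(C)(C)[C@@H]1CO | intermediate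
10 | (1S,2S)-2,6,6-trimethyl-2-[(1E)-penta-1,4-dien-1-yl]cyclohex-3-ene-1-carbaldehyde | C=CC/C=C/[C@@]1(C)C=CCC(C)(C)[C@@H]1C=O | intermediate
11 | methyl 3-methylbut-2-enoate | CC(C)=CC(=O)OC | starting material
12 | [(1-methoxy-3-methylbuta-1,3-dien-1-yl)oxy]trimethylsilane (ketene acetal isomers) | C=C(C)C=C(OC)O[Si](C)(C)C | intermediate
13 | methyl (2E,5S)-5-hydroxy-3-methyl-5-[(1S,2S)-2,6,6-trimethyl-2-[(1E)-penta-1,4-dien-1-yl]cyclohex-3-en-1-yl]pent-2-enoate | C=CC/C=C/[C@@]1(C)C=CCC(C)(C)[C@@H]1[C@@H](O)C/C(C)=C/C(=O)OC | intermediate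
14 | methyl (2E,5S)-5-[(tert-butyldimethylsilyl)oxy]-3-methyl-5-[(1S,2S)-2,6,6-trimethyl-2-[(1E)-penta-1,4-dien-1-yl]cyclohex-3-en-1-yl]pent-2-enoate | C=CC/C=C/[C@@]1(C)C=CCC(C)(C)[C@@H]1[C@@H](O[Si](C)(C)C(C)(C)C)C/C(C)=C/C(=O)OC | intermediate
15 | methyl (2E,5S)-5-[(tert-butyldimethylsilyl)oxy]-3-methyl-5-[(1S,2R)-2,6,6-trimethyl-2-[(1E)-4-oxopent-1-en-1-yl]cyclohex-3-en-1-yl]pent-2-enoate | CC(=O)C/C=C/[C@@]1(C)C=CCC(C)(C)[C@@H]1[C@@H](O[Si](C)(C)C(C)(C)C)C/C(C)=C/C(=O)OC | intermediate
16 | methyl (2E,5S)-5-[(tert-butyldimethylsilyl)oxy]-3-methyl-5-[(1S,2R)-2,6,6-trimethyl-2-{(1E,3Z)-4-[(triethylsilyl)oxy]penta-1,3-dien-1-yl}cyclohex-3-en-1-yl]pent-2-enoate | CC[Si](CC)(CC)O/C(C)=C\C=C\[C@@]1(C)C=CCC(C)(C)[C@@H]1[C@@H](O[Si](C)(C)C(C)(C)C)C/C(C)=C/C(=O)OC | intermediate (not isolated)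
17 | tricyclic ring A/B/C ester: methyl ester (C15) on C14 (14β), 13α-OSiEt3, 13β-Me, 6α-OSiMe2tBu, 8β-Me, 10β-Me, 4,4-Me2, 5α-H, 9α-H, 14α-H, C1=C2 and C11=C12 double bonds | CC[Si](CC)(CC)O[C@@]2(C)C=C[C@@H]3[C@@]4(C)C=CCC(C)(C)[C@@H]4[C@@H](O[Si](C)(C)C(C)(C)C)C[C@@]3(C)[C@@H]2C(=O)OC | intermediate
18 | saturated tricyclic ester: as 17 without the two ring double bonds | CC[Si](CC)(CC)O[C@@]2(C)CC[C@@H]3[C@@]4(C)CCCC(C)(C)[C@@H]4[C@@H](O[Si](C)(C)C(C)(C)C)C[C@@]3(C)[C@@H]2C(=O)OC | intermediate
19 | primary alcohol: 14β-CH2OH, 13α-OSiEt3, 13β-Me, 6α-OSiMe2tBu | CC[Si](CC)(CC)O[C@@]2(C)CC[C@@H]3[C@@]4(C)CCCC(C)(C)[C@@H]4[C@@H](O[Si](C)(C)C(C)(C)C)C[C@@]3(C)[C@@H]2CO | intermediate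
20 | primary iodide: 14β-CH2I, 13α-OSiEt3, 13β-Me, 6α-OSiMe2tBu | CC[Si](CC)(CC)O[C@@]2(C)CC[C@@H]3[C@@]4(C)CCCC(C)(C)[C@@H]4[C@@H](O[Si](C)(C)C(C)(C)C)C[C@@]3(C)[C@@H]2CI | intermediate
21 | tributyl(2-methylprop-2-en-1-yl)stannane | CCCC[Sn](CCCC)(CCCC)CC(C)=C | starting material
22 | 14β-(3-methylbut-3-en-1-yl) tricycle: 13α-OSiEt3, 13β-Me, 6α-OSiMe2tBu | CC[Si](CC)(CC)O[C@@]2(C)CC[C@@H]3[C@@]4(C)CCCC(C)(C)[C@@H]4[C@@H](O[Si](C)(C)C(C)(C)C)C[C@@]3(C)[C@@H]2CCC(C)=C | intermediate
23 | tertiary alcohol: 13α-OH, 13β-Me, 6α-OSiMe2tBu, 14β-(3-methylbut-3-en-1-yl) | O[C@@]2(C)CC[C@@H]3[C@@]4(C)CCCC(C)(C)[C@@H]4[C@@H](O[Si](C)(C)C(C)(C)C)C[C@@]3(C)[C@@H]2CCC(C)=C | intermediate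
24 | 3-bromoprop-1-ene (allyl bromide) | C=CCBr | starting material
25 | allyl ether: 13α-O-CH2CH=CH2, 13β-Me, 6α-OSiMe2tBu, 14β-(3-methylbut-3-en-1-yl) | C=CCO[C@@]2(C)CC[C@@H]3[C@@]4(C)CCCC(C)(C)[C@@H]4[C@@H](O[Si](C)(C)C(C)(C)C)C[C@@]3(C)[C@@H]2CCC(C)=C | intermediate
26 | 6-O-tert-butyldimethylsilyl ether of the target: ring D = C13(α-O)–O–C19H2–C18H=C17(Me)–C16H2–C15H2–C14, (17Z) | C/C1=C/CO[C@@]2(C)CC[C@@H]3[C@@]4(C)CCCC(C)(C)[C@@H]4[C@@H](O[Si](C)(C)C(C)(C)C)C[C@@]3(C)[C@@H]2CC1 | intermediate
27 | CNP0179324.1: (5S,6S,8R,9R,10R,13S,14S,17Z)-tetracyclic ether, 6α-OH, 13α-O–C19 oxocene, 13β-Me, 8β-Me, 10β-Me | C/C1=C/CO[C@@]2(C)CC[C@@H]3[C@@]4(C)CCCC(C)(C)[C@@H]4[C@@H](O)C[C@@]3(C)[C@@H]2CC1 | target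

## Step count and risks

Total step count: 18. Longest linear sequence: 17 steps (1 → 27 through steps 1–5 and 7–18; step 6 is a side branch).

Steps most likely to fail:

Step 10. What may go wrong: loss of endo/exo control (cis-fused B/C isomer), or a [1,5]-silyl shift or hydrolysis of the (Z)-silyloxydiene at the temperature that the β,β-disubstituted enoate needs. The fallback sets out from 15 and returns at 19. The ester is saponified (LiOH, THF/H2O) to the carboxylic acid F1. F1 is converted through its pivalic mixed anhydride (pivaloyl chloride, Et3N) and lithiated oxazolidin-2-one into the N-acyl oxazolidinone F2. Soft enolisation as in step 10 gives the triethylsilyl dienol ether F3. The bidentate Lewis acid Me2AlCl (CH2Cl2, −40 °C) then drives the cycloaddition at low temperature through the chelated acyl oxazolidinone in the endo mode and should give the imide cycloadduct F4. LiBH4 (THF/MeOH) removes the oxazolidinone and gives the diene alcohol F5, and hydrogenation (H2, PtO2) of F5 gives 19.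

Step 1. What may go wrong: O-acylation (enol ester formation) or incomplete reaction of the hindered tetrasubstituted magnesium enolate with the acid chloride. The fallback sets out from 1 and 2 and returns at 6. The same conjugate addition is quenched with Me3SiCl to give the trimethylsilyl enol ether F6. Mukaiyama aldol addition of F6 to pent-4-enal (TiCl4, CH2Cl2, −78 °C) forms the C10–C9 bond anti to the C5 substituent and gives the β-hydroxy ketone F7 as a mixture of carbinol epimers. Dess–Martin oxidation of F7 gives 6.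

Step 7. What may go wrong: poor facial selectivity at C6 if catalyst control cannot override the hindered α-centre, or partial formation of the (Z)-enoate, which lactonises. The fallback sets out from 10 and returns at 14. Asymmetric propargylation of the aldehyde with allenylboronic acid pinacol ester and a chiral BINOL-derived phosphoric acid gives the homopropargylic alcohol F8. Silylation (tBuMe2SiOTf, 2,6-lutidine) gives the silyl ether F9. Zirconium-catalysed methylalumination of the terminal alkyne of F9 (Me3Al, Cp2ZrCl2) followed by ClCO2Me builds the (E)-3-methyl enoate stereospecifically and gives 14.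

Further compounds
F1 | step 10 | (2E,5S)-5-[(tert-butyldimethylsilyl)oxy]-3-methyl-5-[(1S,2R)-2,6,6-trimethyl-2-[(1E)-4-oxopent-1-en-1-yl]cyclohex-3-en-1-yl]pent-2-enoic acid | CC(=O)C/C=C/[C@@]1(C)C=CCC(C)(C)[C@@H]1[C@@H](O[Si](C)(C)C(C)(C)C)C/C(C)=C/C(=O)O
F2 | step 10 | 3-acyl oxazolidin-2-one (imide) of acid F1 | CC(=O)C/C=C/[C@@]1(C)C=CCC(C)(C)[C@@H]1[C@@H](O[Si](C)(C)C(C)(C)C)C/C(C)=C/C(=O)N2CCOC2=O
F3 | step 10 | (1E,3Z)-triethylsilyl dienol ether of imide F2 | CC[Si](CC)(CC)O/C(C)=C\C=C\[C@@]1(C)C=CCC(C)(C)[C@@H]1[C@@H](O[Si](C)(C)C(C)(C)C)C/C(C)=C/C(=O)N2CCOC2=O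
F4 | step 10 | tricyclic imide cycloadduct (as 17 with the oxazolidinone in place of OMe) | CC[Si](CC)(CC)O[C@@]2(C)C=C[C@@H]3[C@@]4(C)C=CCC(C)(C)[C@@H]4[C@@H](O[Si](C)(C)C(C)(C)C)C[C@@]3(C)[C@@H]2C(=O)N5CCOC5=O
F5 | step 10 | tricyclic diene alcohol (as 19 with C1=C2 and C11=C12 double bonds) | CC[Si](CC)(CC)O[C@@]2(C)C=C[C@@H]3[C@@]4(C)C=CCC(C)(C)[C@@H]4[C@@H](O[Si](C)(C)C(C)(C)C)C[C@@]3(C)[C@@H]2CO
F6 | step 1 | dimethyl(propan-2-yloxy){[(1S)-2,6,6-trimethyl-3-[(trimethylsilyl)oxy]cyclohex-2-en-1-yl]methyl}silane | CC1=C(O[Si](C)(C)C)CCC(C)(C)[C@@H]1C[Si](C)(C)OC(C)C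
F7 | step 1 | (2S,3S)-3-{[dimethyl(propan-2-yloxy)silyl]methyl}-2-(1-hydroxypent-4-en-1-yl)-2,4,4-trimethylcyclohexan-1-one (carbinol epimers) | C=CCCC(O)[C@@]1(C)C(=O)CCC(C)(C)[C@@H]1C[Si](C)(C)OC(C)C
F8 | step 7 | (1S)-1-[(1S,2S)-2,6,6-trimethyl-2-[(1E)-penta-1,4-dien-1-yl]cyclohex-3-en-1-yl]but-3-yn-1-ol | C=CC/C=C/[C@@]1(C)C=CCC(C)(C)[C@@H]1[C@@H](O)CC#C
F9 | step 7 | tert-butyldimethylsilyl ether of F8 | C=CC/C=C/[C@@]1(C)C=CCC(C)(C)[C@@H]1[C@@H](O[Si](C)(C)C(C)(C)C)CC#C
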